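**Two exits.** I set the two exits of D side by side. The loss to G ran at 0.00275 s⁻¹ whatever the feed of Z did, while the capture by Z ran at 0.0843 L mol⁻¹ s⁻¹ times cZ, a pseudo-first-order rate in D that moved with cZ.

    D + Z → D.Z (k1 = 0.0843 L mol⁻¹ s⁻¹)
    D → G (k2 = 0.00275 s⁻¹)
    2 Z → Z2 (k3 = 0.00541 L mol⁻¹ s⁻¹)

all flasks: D 0.10 M; time 2.0 h
- oak: Z 0.600 equiv (fed, over 2.0 min); the fed solution adds 0.10 times the starting volume
- ash: Z 0.600 equiv (fed, over 4.0 min); the fed solution adds 0.10 times the starting volume
- cedar: Z 0.600 equiv (fed, over 8.0 min); the fed solution adds 0.10 times the starting volume

- where a step has two of a species, its rate is k times that concentration squared, and two are used at each turn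
- every charge counts on the volume at the start, and the solution that is fed holds the whole dose
- "hardly changes" means that all values lie within two and a half points (for a concentration: within two and a half percent of the largest)
- run time (oak): 2.0 h

* amount of D.Z at the end, in percent of the D charged for oak, ash, cedar, in this order
* how that number moves from the first to the last of them (rises, then falls / rises all the way / falls, then rises / hardly changes / falls all the way)

**Break-even.** I divided the loss constant by the capture constant and got 0.0326 M, the cZ at which the two exits of D run equally fast: the break-even concentration. At any moment, the share of D going to D.Z is cZ over cZ plus this value.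

**The race.** The whole dose, in the volume after the feed, gave 0.0545 M, which is 1.67 times break-even. But Z is used up as D.Z forms, so I expected cZ to spend the race near break-even, not at that figure. I therefore took an even split, 0.5, of the D still present when Z came.

**The wait.** A steady feed delivers its Z, on average, half a feed time late. During that wait, D decays with a lifetime of 6.06 min. The fraction of D surviving the wait was 0.848 for oak, 0.719 for ash and 0.517 for cedar. Applying the even split gave me 42.4%, 35.9% and 25.8%. Held against the possible shapes, these figures gave: falls all the way. For oak, that yield left cZ, by my subtraction on the volume after the feed, at 0.0160 M, under break-even, so the split held together.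

**The forecast.** It gave 40.5%, 36% and 29.5%, falls all the way, on the grounds that “Slower dosing keeps Z low while D is decaying”, and its cedar figure stood above mine.

**The result.** The flasks gave 40.8%, 36.8% and 29.8%: falls all the way. My cedar figure lay 4 percentage points low.

**Why it falls.** Taking away the loss of D to G removes the fall: the change from oak to cedar goes from −11 points to 0.83 points. Break-even shows where that loss bites. At the end of its feed, oak held cZ at 0.0390 M, above 0.0326 M, with 57.6% of its D still free. At the end of its feed, cedar held cZ at 0.0312 M, under break-even, with 13.6% of its D still free.

All constants belong to no real substance; the rest is arithmetic.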